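**Retrosynthetic overview**
- Gardenin C is taken back to the racemic flavanone 16 and then to the cis-flavan-4-ol 15; only the oxidation level of ring C changes (desilylation, C4 oxidation, C2–C3 dehydrogenation).
- The strategy rests on ring A: C8a carries the ring oxygen O1 and lies between C8 (OMe) and C4a, so C8a=C4a can come from the enol ether C6=C5 of a dihydropyran, and C5 (OH), C6, C7 and C8 (all O-substituted) from the four carbons of a squarate.
- Ring A is therefore opened at C5–C4a: chromanol 14 comes from ring expansion of the 4-methoxy-4-(dihydropyran-6-yl)cyclobutenone 11.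
- 11 comes from the C6-lithiated dihydropyran 7 and dimethyl squarate, with the alkoxide capped as the future C8 methyl ether; ring C comes from a hetero-Diels–Alder reaction of the ring B aldehyde with Danishefsky's diene, followed by a cis-selective Luche reduction.
- Ring order: B (bought), C, then A.

Key step: step 6

Assumption: the target has no stereocentre, so C2 and C4 of the pyran are carried as the racemic cis pair (one enantiomer, 2R,4R, is drawn) and the quaternary cyclobutenone carbon of 10 and 11 as a mixture of both epimers.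

**Step 1**
Reactants: 1 3-hydroxy-4,5-dimethoxybenzaldehyde
Product: 2 3,4-dimethoxy-5-(triisopropylsilyloxy)benzaldehyde
Conditions: TIPSCl, imidazole, DMF, rt
Reagents that add atoms: triisopropylsilyl chloride, CC(C)[Si](Cl)(C(C)C)C(C)C
Why: Imidazole-promoted silylation of a phenol; the bulky aryl silyl ether should tolerate tBuLi and directs ortho-lithiation poorly, whereas a benzyl ether would be deprotonated at its CH2 group in step 5.

**Step 2**
Reactants: 2 3,4-dimethoxy-5-(triisopropylsilyloxy)benzaldehyde; 3 Danishefsky's diene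
Product: 5 2-[3,4-dimethoxy-5-(triisopropylsilyloxy)phenyl]-2,3-dihydro-4H-pyran-4-one (racemic), via methoxy silyloxy dihydropyran cycloadduct 4 (not isolated)
Conditions: ZnCl2, THF, rt; then TFA, CH2Cl2, 0 °C
Reagents that add atoms: none
Why: Lewis acid-catalysed hetero-Diels–Alder reaction of an aldehyde with Danishefsky's diene, after which acid removes methanol and the trimethylsilyl group from cycloadduct 4 to give the vinylogous ester; the one stereocentre forms as the racemate.

**Step 3**
Reactants: 5 2-[3,4-dimethoxy-5-(triisopropylsilyloxy)phenyl]-2,3-dihydro-4H-pyran-4-one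
Product: 6 cis-(2R*,4R*)-2-[3,4-dimethoxy-5-(triisopropylsilyloxy)phenyl]-3,4-dihydro-2H-pyran-4-ol (racemic)
Conditions: NaBH4, CeCl3·7H2O, MeOH, −78 → −20 °C; basic work-up
Reagents that add atoms: none
Why: Luche reduction gives 1,2-addition of hydride to the enone carbonyl; hydride should enter axially on the half-chair that holds the aryl group pseudo-equatorial, so the C4 hydroxyl becomes pseudo-equatorial and cis to the C2 aryl group.

**Step 4**
Reactants: 6 cis-2-[3,4-dimethoxy-5-(triisopropylsilyloxy)phenyl]-3,4-dihydro-2H-pyran-4-ol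
Product: 7 cis-(2R*,4R*)-2-[3,4-dimethoxy-5-(triisopropylsilyloxy)phenyl]-4-(triisopropylsilyloxy)-3,4-dihydro-2H-pyran
Conditions: TIPSOTf, 2,6-lutidine, CH2Cl2, −78 → 0 °C
Reagents that add atoms: triisopropylsilyl trifluoromethanesulfonate, CC(C)[Si](OS(=O)(=O)C(F)(F)F)(C(C)C)C(C)C
Why: Silylation of a secondary allylic alcohol with a silyl triflate and a hindered pyridine base, which keeps the acid-sensitive enol ether intact; triisopropylsilyl is chosen because it has no Si–CH3 group that tBuLi could deprotonate.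

**Step 5**
Reactants: 7 cis-2-[3,4-dimethoxy-5-(triisopropylsilyloxy)phenyl]-4-(triisopropylsilyloxy)-3,4-dihydro-2H-pyran; 8 dimethyl squarate
Product: 11 4-[(2R*,4R*)-2-[3,4-dimethoxy-5-(triisopropylsilyloxy)phenyl]-4-(triisopropylsilyloxy)-3,4-dihydro-2H-pyran-6-yl]-2,3,4-trimethoxycyclobut-2-en-1-one (both epimers at the cyclobutenone carbon), via C6-lithiated dihydropyran 9 (not isolated), via lithium alkoxide adduct 10 (not isolated)
Conditions: tBuLi (1.5 equiv), THF, −78 → 0 °C; then cannulated into 8 (2 equiv), THF, −78 °C; then MeOTf, −78 → 0 °C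
Reagents that add atoms: methyl trifluoromethanesulfonate, COS(=O)(=O)C(F)(F)F
Why: α-Lithiation of the cyclic enol ether at its oxygen-bearing vinylic carbon C6 (as with silyl-protected glycals; the hold at 0 °C also destroys surplus tBuLi), 1,2-addition of the vinyllithium to one carbonyl of the squarate and O-methylation of the tertiary lithium alkoxide with MeOTf; the new quaternary carbon forms as both epimers, which converge in step 6.

**Step 6**
Reactants: 11 4-[2-aryl-4-(triisopropylsilyloxy)-3,4-dihydro-2H-pyran-6-yl]-2,3,4-trimethoxycyclobut-2-en-1-one (aryl = 3,4-dimethoxy-5-(triisopropylsilyloxy)phenyl)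
Product: 14 cis-(2R*,4R*)-2-[3,4-dimethoxy-5-(triisopropylsilyloxy)phenyl]-6,7,8-trimethoxy-4-(triisopropylsilyloxy)chroman-5-ol, via dienylketene 12 (not isolated), via cyclohexadienone 13 (not isolated)
Conditions: toluene (degassed, dilute), 110 °C, Ar
Reagents that add atoms: none
Why: On heating, the C1–C4 bond of the cyclobutenone should break in a conrotatory four-electron electrocyclic opening to dienylketene 12, in which the electron-donating C4 methoxy group has rotated outward and the dihydropyranyl group inward, next to the ketene. The ketene carbon then bonds to the nucleophilic β-carbon C5 of the enol ether in a thermal six-electron (disrotatory) electrocyclization, which closes the six-membered ring A by forming the C5–C4a bond of the chroman, and dienone 13 tautomerizes by loss of the C4a hydrogen to the phenol. This is the Moore rearrangement of a 4-alkoxy-4-alkenylcyclobutenone, the reaction type by which squarate adducts of lithiated dihydropyrans and glycals are turned into pyran-fused para-alkoxyphenols. No lasting stereocentre is created (C4a of 13 is lost on aromatization) and C2 and C4 are not touched, so the cis relationship is kept. The step needs torquoselectivity, which the outward preference of the oxygen donor at C4 supplies for both epimers of 11, and a single site of closure, which is given because the enol ether has only one vinylic CH carbon; the mechanism also fixes the oxygen pattern, the ketene carbon becoming C5–OH and the capped carbinol carbon C8–OMe.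

**Step 7**
Reactants: 14 cis-2-[3,4-dimethoxy-5-(triisopropylsilyloxy)phenyl]-6,7,8-trimethoxy-4-(triisopropylsilyloxy)chroman-5-ol
Product: 15 cis-(2R*,4R*)-2-(3-hydroxy-4,5-dimethoxyphenyl)-6,7,8-trimethoxychroman-4,5-diol
Conditions: TBAF, AcOH (1:1), THF, 0 °C → rt, Ar
Reagents that add atoms: none
Why: Fluoride-mediated cleavage of the aryl and the secondary alkyl silyl ether (Si–F bond formation); the acetic acid buffer keeps the electron-rich phenol from standing as its phenoxide, and the absence of strong acid avoids ionization of the benzylic C4 alcohol.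

**Step 8**
Reactants: 15 cis-2-(3-hydroxy-4,5-dimethoxyphenyl)-6,7,8-trimethoxychroman-4,5-diol
Product: 16 5-hydroxy-2-(3-hydroxy-4,5-dimethoxyphenyl)-6,7,8-trimethoxychroman-4-one (racemic flavanone)
Conditions: activated MnO2 (excess), CH2Cl2/EtOAc, rt, Ar
Reagents that add atoms: none
Why: MnO2 oxidation of an activated benzylic alcohol, as in the oxidation of hydroxybenzyl alcohols to hydroxyaryl carbonyl compounds; the new C4 carbonyl is hydrogen-bonded to the C5 hydroxyl, which deactivates ring A toward further oxidation.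

**Step 9**
Reactants: 16 5-hydroxy-2-(3-hydroxy-4,5-dimethoxyphenyl)-6,7,8-trimethoxychroman-4-one
Product: 18 Gardenin C, via 3-iodoflavanone 17 (not isolated)
Conditions: I2 (10 mol %), DMSO, 120 °C
Reagents that add atoms: none
Why: Iodine-catalysed dehydrogenation of a flavanone to a flavone (iodination at C3, elimination of HI, reoxidation of HI by DMSO), a reaction that tolerates free phenolic hydroxyls; it removes the last stereocentre.

**Compound list**
1 | 3-hydroxy-4,5-dimethoxybenzaldehyde | COc1cc(C=O)cc(O)c1OC | starting material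
2 | 3,4-dimethoxy-5-(triisopropylsilyloxy)benzaldehyde | COc1cc(C=O)cc(O[Si](C(C)C)(C(C)C)C(C)C)c1OC | intermediate
3 | Danishefsky's diene, (E)-1-methoxy-3-(trimethylsilyloxy)buta-1,3-diene | CO/C=C/C(=C)O[Si](C)(C)C | starting material
4 | 6-[3,4-dimethoxy-5-(triisopropylsilyloxy)phenyl]-2-methoxy-4-(trimethylsilyloxy)-5,6-dihydro-2H-pyran (racemic, mixture at the acetal carbon) | COC1C=C(O[Si](C)(C)C)C[C@H](c2cc(OC)c(OC)c(O[Si](C(C)C)(C(C)C)C(C)C)c2)O1 | intermediate (not isolated)
5 | 2-[3,4-dimethoxy-5-(triisopropylsilyloxy)phenyl]-2,3-dihydro-4H-pyran-4-one (racemic) | O=C1C[C@H](c2cc(OC)c(OC)c(O[Si](C(C)C)(C(C)C)C(C)C)c2)OC=C1 | intermediate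
6 | cis-(2R*,4R*)-2-[3,4-dimethoxy-5-(triisopropylsilyloxy)phenyl]-3,4-dihydro-2H-pyran-4-ol (racemic) | C1=C[C@H](O)C[C@H](c2cc(OC)c(OC)c(O[Si](C(C)C)(C(C)C)C(C)C)c2)O1 | intermediate
7 | cis-(2R*,4R*)-2-[3,4-dimethoxy-5-(triisopropylsilyloxy)phenyl]-4-(triisopropylsilyloxy)-3,4-dihydro-2H-pyran (racemic) | C1=C[C@H](O[Si](C(C)C)(C(C)C)C(C)C)C[C@H](c2cc(OC)c(OC)c(O[Si](C(C)C)(C(C)C)C(C)C)c2)O1 | intermediate
8 | dimethyl squarate (3,4-dimethoxycyclobut-3-ene-1,2-dione) | COC1=C(OC)C(=O)C1=O | starting material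
9 | 6-lithio derivative of 7 | [Li]C1=C[C@H](O[Si](C(C)C)(C(C)C)C(C)C)C[C@H](c2cc(OC)c(OC)c(O[Si](C(C)C)(C(C)C)C(C)C)c2)O1 | intermediate (not isolated)
10 | lithium 1-[2-aryl-4-(triisopropylsilyloxy)-3,4-dihydro-2H-pyran-6-yl]-2,3-dimethoxy-4-oxocyclobut-2-en-1-olate (both epimers at the carbinol carbon) | COC1=C(OC)C(O[Li])(C2=C[C@H](O[Si](C(C)C)(C(C)C)C(C)C)C[C@H](c3cc(OC)c(OC)c(O[Si](C(C)C)(C(C)C)C(C)C)c3)O2)C1=O | intermediate (not isolated)
11 | 4-[(2R*,4R*)-2-[3,4-dimethoxy-5-(triisopropylsilyloxy)phenyl]-4-(triisopropylsilyloxy)-3,4-dihydro-2H-pyran-6-yl]-2,3,4-trimethoxycyclobut-2-en-1-one (racemic cis pyran, both epimers at the cyclobutenone carbon) | COC1=C(OC)C(OC)(C2=C[C@H](O[Si](C(C)C)(C(C)C)C(C)C)C[C@H](c3cc(OC)c(OC)c(O[Si](C(C)C)(C(C)C)C(C)C)c3)O2)C1=O | intermediate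
12 | (3Z)-2,3,4-trimethoxy-4-[2-aryl-4-(triisopropylsilyloxy)-3,4-dihydro-2H-pyran-6-yl]buta-1,3-dien-1-one (dienylketene) | O=C=C(OC)/C(OC)=C(OC)\C1=C[C@H](O[Si](C(C)C)(C(C)C)C(C)C)C[C@H](c2cc(OC)c(OC)c(O[Si](C(C)C)(C(C)C)C(C)C)c2)O1 | intermediate (not isolated)
13 | 2-[3,4-dimethoxy-5-(triisopropylsilyloxy)phenyl]-6,7,8-trimethoxy-4-(triisopropylsilyloxy)-2,3,4,4a-tetrahydro-5H-chromen-5-one (C4a unassigned) | COc1cc([C@H]2C[C@@H](O[Si](C(C)C)(C(C)C)C(C)C)C3C(=O)C(OC)=C(OC)C(OC)=C3O2)cc(O[Si](C(C)C)(C(C)C)C(C)C)c1OC | intermediate (not isolated)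
14 | cis-(2R*,4R*)-2-[3,4-dimethoxy-5-(triisopropylsilyloxy)phenyl]-6,7,8-trimethoxy-4-(triisopropylsilyloxy)chroman-5-ol (racemic) | COc1cc([C@H]2C[C@@H](O[Si](C(C)C)(C(C)C)C(C)C)c3c(O)c(OC)c(OC)c(OC)c3O2)cc(O[Si](C(C)C)(C(C)C)C(C)C)c1OC | intermediate
15 | cis-(2R*,4R*)-2-(3-hydroxy-4,5-dimethoxyphenyl)-6,7,8-trimethoxychroman-4,5-diol (racemic) | COc1cc([C@H]2C[C@@H](O)c3c(O)c(OC)c(OC)c(OC)c3O2)cc(O)c1OC | intermediate
16 | 5-hydroxy-2-(3-hydroxy-4,5-dimethoxyphenyl)-6,7,8-trimethoxychroman-4-one (racemic) | COc1cc([C@H]2CC(=O)c3c(O)c(OC)c(OC)c(OC)c3O2)cc(O)c1OC | intermediate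
17 | 5-hydroxy-2-(3-hydroxy-4,5-dimethoxyphenyl)-3-iodo-6,7,8-trimethoxychroman-4-one (mixture of diastereomers) | COc1cc(C2Oc3c(OC)c(OC)c(OC)c(O)c3C(=O)C2I)cc(O)c1OC | intermediate (not isolated)
18 | Gardenin C, 5-hydroxy-2-(3-hydroxy-4,5-dimethoxyphenyl)-6,7,8-trimethoxy-4H-chromen-4-one | COc1cc(-c2cc(=O)c3c(O)c(OC)c(OC)c(OC)c3o2)cc(O)c1OC | target

**Step count**
Total steps: 9. Longest linear sequence: 9 steps (1 → 18); compounds 3 and 8 enter as bought reagents.

**Steps most likely to fail**

1. Step 5. tBuLi may deprotonate the benzylic C2–H or an aromatic C–H of ring B in competition with the vinylic C6–H, and base that survives may add to the squarate. The fallback sets out from 7 and comes back at 11, using anomeric sulfone chemistry. Benzenesulfinic acid (CH2Cl2, rt) is added across the enol ether of 7 to give 2-[3,4-dimethoxy-5-(triisopropylsilyloxy)phenyl]-6-(phenylsulfonyl)-4-(triisopropylsilyloxy)tetrahydropyran F1. Its C6–H, acidified by the sulfone, is removed with nBuLi at −78 °C, where benzylic and aryl C–H bonds are not attacked. The carbanion is added to 8 and the alkoxide is methylated with MeOTf to give 2,3,4-trimethoxy-4-[6-(phenylsulfonyl)tetrahydropyran-6-yl]cyclobutenone F2. DBU in toluene then eliminates benzenesulfinic acid across C5–C6 to give 11.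

2. Step 6. At 110 °C the phenol product may lose the C4 silyloxy group through ortho-quinone methide formation, or the electron-rich phenol may be oxidized by traces of air. The fallback sets out from 1 and comes back at 18; it gives up the ring expansion and closes ring C onto a bought ring A. Compound 1 is benzylated (BnBr, K2CO3, DMF) to 3-benzyloxy-4,5-dimethoxybenzaldehyde F3. Claisen–Schmidt condensation with bought 2'-hydroxy-3',4',5',6'-tetramethoxyacetophenone (KOH, EtOH) gives (E)-3-(3-benzyloxy-4,5-dimethoxyphenyl)-1-(2-hydroxy-3,4,5,6-tetramethoxyphenyl)prop-2-en-1-one F4. Oxidative cyclization with I2 (catalytic) in DMSO at 130 °C gives 2-(3-benzyloxy-4,5-dimethoxyphenyl)-5,6,7,8-tetramethoxy-4H-chromen-4-one F5. BCl3 (CH2Cl2, −78 → 0 °C) then cleaves the benzyl ether and, by chelation to the C4 carbonyl, the C5 methyl ether to give 18.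

3. Step 8. The oxidant may attack the electron-rich phenols (radical coupling or quinone formation) faster than it oxidizes the C4 carbinol. The fallback sets out from 15 and comes back at 16; it masks both phenols before the oxidation. Selective O-benzylation of the two phenols (BnBr, K2CO3, DMF, rt) gives cis-5-benzyloxy-2-(3-benzyloxy-4,5-dimethoxyphenyl)-6,7,8-trimethoxychroman-4-ol F6. Dess–Martin oxidation (NaHCO3, CH2Cl2) gives 5-benzyloxy-2-(3-benzyloxy-4,5-dimethoxyphenyl)-6,7,8-trimethoxychroman-4-one F7. Hydrogenolysis (H2, Pd/C, EtOAc) then gives 16.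

**Further compounds**
F1 | step 5 | 2-[3,4-dimethoxy-5-(triisopropylsilyloxy)phenyl]-6-(phenylsulfonyl)-4-(triisopropylsilyloxy)tetrahydropyran (cis at C2/C4, mixture at C6) | O=S(=O)(c1ccccc1)C1C[C@H](O[Si](C(C)C)(C(C)C)C(C)C)C[C@H](c2cc(OC)c(OC)c(O[Si](C(C)C)(C(C)C)C(C)C)c2)O1
F2 | step 5 | 4-[2-[3,4-dimethoxy-5-(triisopropylsilyloxy)phenyl]-6-(phenylsulfonyl)-4-(triisopropylsilyloxy)tetrahydropyran-6-yl]-2,3,4-trimethoxycyclobut-2-en-1-one (mixture of diastereomers) | COC1=C(OC)C(OC)(C2(S(=O)(=O)c3ccccc3)C[C@H](O[Si](C(C)C)(C(C)C)C(C)C)C[C@H](c3cc(OC)c(OC)c(O[Si](C(C)C)(C(C)C)C(C)C)c3)O2)C1=O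
F3 | step 6 | 3-benzyloxy-4,5-dimethoxybenzaldehyde | COc1cc(C=O)cc(OCc2ccccc2)c1OC
F4 | step 6 | (E)-3-(3-benzyloxy-4,5-dimethoxyphenyl)-1-(2-hydroxy-3,4,5,6-tetramethoxyphenyl)prop-2-en-1-one | COc1cc(/C=C/C(=O)c2c(O)c(OC)c(OC)c(OC)c2OC)cc(OCc2ccccc2)c1OC
F5 | step 6 | 2-(3-benzyloxy-4,5-dimethoxyphenyl)-5,6,7,8-tetramethoxy-4H-chromen-4-one | COc1cc(-c2cc(=O)c3c(OC)c(OC)c(OC)c(OC)c3o2)cc(OCc2ccccc2)c1OC
F6 | step 8 | cis-(2R*,4R*)-5-benzyloxy-2-(3-benzyloxy-4,5-dimethoxyphenyl)-6,7,8-trimethoxychroman-4-ol (racemic) | COc1cc([C@H]2C[C@@H](O)c3c(OCc4ccccc4)c(OC)c(OC)c(OC)c3O2)cc(OCc2ccccc2)c1OC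
F7 | step 8 | 5-benzyloxy-2-(3-benzyloxy-4,5-dimethoxyphenyl)-6,7,8-trimethoxychroman-4-one (racemic) | COc1cc([C@H]2CC(=O)c3c(OCc4ccccc4)c(OC)c(OC)c(OC)c3O2)cc(OCc2ccccc2)c1OC
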